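- Time comes first. Both new flasks stop at 15 d, and both earlier runs are still climbing there: over their final 7.00 d E gains 5.1 percentage points in the south-west run and 4.9 points in the west run. So you compare charges at one fixed time.

common to all: G 0.50 M
- south-west: D 0.66 equiv; run made earlier
- west: D 2.2 equiv; run made earlier
- Saturday's: D 1.20 equiv; time 15 d
- Monday's: D 3.00 equiv; time 15 d

| run | time / d | E / % |
|---|---|---|
| south-west | 1.25 | 14.3 |
| south-west | 4.00 | 18.2 |
| south-west | 8.00 | 22.5 |
| south-west | 10.0 | 24.5 |
| south-west | 15.0 | 27.6 |
| west | 1.25 | 23.0 |
| west | 2.50 | 23.6 |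
| west | 4.00 | 25.8 |
| west | 8.00 | 32.2 |
| west | 15.0 | 37.1 |

(standard deviation of a reading: 1 percentage point)



- which of these holds the largest part of the G at the end of Saturday's (G / E / L)
- which of these holds the largest part of the G at the end of Monday's (G / E / L)
- final E in Saturday's, as a percentage of the G charged

- Next, c(G): both earlier runs stand at 0.50 M, so they give you no reading of what turning it does.
- Then the D charge, and here you count e-folds. From 0.66 equiv to 2.2 equiv is 1.20 e-folds, and E at 15 d rises from 27.6 % to 37.1 %. That gives the gain, the points of E at 15 d won per e-fold of D charged with c(G) held at 0.50 M, read from these scattered readings as 7.9 points.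
- Two runs give no test of that straight line in ln(D), so treat it as a working rule.
- Saturday's lies 0.598 e-folds above the south-west run, so this reckoning puts its E at 32.3 %.
- The forecast gives 32 % for E, with G leading in Saturday's and G in Monday's, where “G probably still leads narrowly”.
- Saturday's ends with G 51.8 %, E 34.7 % and L 13.6 %. Monday's ends with G 32.0 %, E 39.8 % and L 28.2 %, so E leads there, against the forecast.

    D + E ⇌ L (K = 22.0 M⁻¹, k = 0.0653 M⁻¹ h⁻¹)
    G + D → E (k = 0.0280 M⁻¹ h⁻¹)
    2 D → X (k = 0.0267 M⁻¹ h⁻¹)

- The gain put Saturday's E at 32.3 %, and the flask gives 34.7 %. For a neighbour of Saturday's charged with 4.80 equiv of D it gives 43.3 %, and that flask gives 39.9 %.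
- In Saturday's, the relaxation half-life of D + E and L, both ways together, is 1.92 d at 15.0 d, shorter than the 15 d of the run.
- D, the limiting reagent of Saturday's, ends at 1.9 % of its charge, and from 7.50 d to 15.0 d E goes from 28.1 % to 34.7 % while L goes from 16.0 % to 13.6 %.

(The readings are calculated with constants of no real substance, and the scatter is random.)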